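(The earlier runs and the new flask are calculated on assumed constants, noise included.)

A decay constant fitted at one temperature looks finished, and the pitfall is to carry it unchanged into a colder flask.

| flask | substrate | temperature | remark | time |
|---|---|---|---|---|
| beta | 10 mM | 120 °C | run made earlier |  |
| Wednesday's | 20 mM |  | at 120 °C until 6.0 min, from then on at 80 °C | 12 min |
| Friday's | 20 mM | 120 °C |  | 12 min |
| Saturday's | 20 mM | 80 °C |  | 12 min |
| Thursday's | 20 mM | 100 °C |  | 12 min |

beta run (percent of the substrate charged)

| time / s | intermediate A / % | target / % |
|---|---|---|
| 10.0 | 65.0 | 4.2 |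
| 20.0 | 41.3 | 22.6 |
| 30.0 | 24.8 | 35.9 |
| 40.0 | 16.5 | 52.4 |
| 50.0 | 8.2 | 63.5 |
| 60.0 | 5.9 | 75.4 |
| 80.0 | 1.1 | 86.6 |

(standard deviation of a reading: 1 percentage point)

- the earlier runs do not show what temperature does; that part of a forecast is a guess

- the flask with the highest amount of intermediate A, in percent of the substrate charged ("all alike" if they lie within 1.5 percentage points) (Wednesday's / Friday's / Saturday's / Thursday's / all alike)
- final intermediate A, as a percentage of the substrate charged, in Wednesday's
- final intermediate A, as a percentage of the substrate charged, in Friday's
- final intermediate A, as a percentage of the substrate charged, in Saturday's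
- final intermediate A, as a percentage of the substrate charged, in Thursday's

In the beta run, intermediate A fell from 65.0% to 5.9% between the first and sixth readings, so I read a first-order lifetime of 20.8 s. I carried this lifetime, the time in which intermediate A falls by a factor e. A flask's time divided by it counts lifetimes, and for a flask that starts with its whole charge as intermediate A, the share left is e to the minus count.

Two extreme versions can be solved in the head. The hot one is Friday's, at the temperature of the beta run: if a charge twice as large leaves the lifetime alone, its time holds 34.6 lifetimes and leaves a share of <0.001%. Wednesday's has 17.3 lifetimes before its cooling, so it belongs with Friday's. The cold extreme is a flask in which intermediate A does not decay at all and stands at 100 percent of the charge.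

Saturday's and Thursday's must lie between these, at a place the beta run cannot show. I guessed with the old rule that a rate doubles every 10 degrees. That slows Saturday's by 16.0, giving 2.16 lifetimes and a share of 11.5%. Thursday's is slowed by 4.00 and keeps 0.0177%.

The forecast guessed an activation energy of about 100 kJ/mol and named Saturday's: “Saturday's should be highest, but its value is very uncertain”. It gave Saturday's 28%, between 6% and 60%, which is more than my share. It gave Thursday's 1%, Wednesday's 0.1% and Friday's 0.1%.

The simulation put Saturday's highest, with 24.2% of intermediate A in Saturday's, 0.0397% in Thursday's, 0% in Wednesday's and 0% in Friday's.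

    substrate → intermediate A (k = 0.130 s⁻¹, Ea = 90.0 kJ mol⁻¹)
    intermediate A → intermediate B (k = 0.0110 s⁻¹, Ea = 91.0 kJ mol⁻¹)
    intermediate B → target (k = 0.00700 s⁻¹, Ea = 112 kJ mol⁻¹)
    substrate + target → side product (k = 0.0480 M⁻¹ s⁻¹, Ea = 56.0 kJ mol⁻¹)
    substrate → decomposition product (k = 5.70 × 10⁻⁶ s⁻¹, Ea = 123 kJ mol⁻¹)
    (constants at 100 °C)

In Saturday's, substrate was down to 0.0117% at 6.00 min, and from then to 12.0 min intermediate A fell from 51.4% to 24.2%, so its lifetime was 7.98 min, which is 23.0 times the 20.8 s of the beta run. At 0.460 min in Saturday's, intermediate A was being made 12.4 times faster than it was used up, each step taken net. With that lifetime, the 24.2% of Saturday's, carried on from 12 min to a reading at 20 min, comes to 8.88%, and that reading held 8.89%.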